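## Structural features

The target is a spirocyclic acylphloroglucinol-type triketone. Ring A is a cyclohexane-1,3,5-trione, drawn as its C-6 enol, with two prenyl groups on C-1, carbonyls at C-2 and C-4 and an isobutyryl group on C-5. It shares the spiro carbon S with ring B (S, C-a, C-b, C-c, C-d, C-e), a cyclohexane that is trans-fused through C-b/C-c to the cyclopentane ring C (C-b, C-c, C-h, C-g, C-f).

There are five stereocentres. Four are contiguous: C-f (tertiary carbinol with methyl, ring C), the ring-fusion methines C-b and C-c, and C-d (tertiary carbinol with methyl, ring B). The fifth, S, lies two bonds from C-d through C-e.

The fragile groups are: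
- the enolised β-triketone, which is acidic, ambident towards alkylating agents, and open to retro-Claisen cleavage once C-1 is quaternary and C-2 can no longer enolise;
- the two tertiary alcohols, which can dehydrate, the one on C-d also being placed to add to C-2;
- the two prenyl double bonds, which rule out hydrogenation, strong acid and electrophilic oxidants late in the route.

The real difficulty is S. Its substituents are two ring B methylenes and two carbonyl carbons, C-2 and C-4, which differ only one atom further out (diprenyl C-1 against acyl C-5). No reagent can tell the two flanks apart unless they are made different beforehand.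

The key step exploits the chair of ring B. The C-2 carbonyl is axial on S and 1,3-cis to the axial oxygen on C-d, so the two can be tied into a γ-lactone (a 6-oxabicyclo[3.2.1]octan-7-one). That marks C-2 as an ester-type carbonyl while C-4 stays free to carry the acyl side chain. An intramolecular Claisen condensation of the side-chain terminus C-1 onto the lactone carbonyl then forms C-1–C-2, closes ring A and gives back the C-d hydroxyl.

A two-atom bridge can only span the diaxial positions of the trans-fused chair. The configurations of C-d and S therefore follow from C-b and C-c and need no separate control.

## Logic of the disconnections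

**13 ⇒ 12.** The O–Si bond on the ring C oxygen is cut. The alcohol must be masked through the acid chloride and strong-base steps, and a silyl ether can be removed last by fluoride. Nothing is gained in skeleton. The forward step must spare the prenyl groups and the enolised triketone and must not generate the C-d alkoxide.

**12 ⇒ 10 + 11.** Both C-1–CH2 bonds are cut. C-1 is the only ring A carbon that still carries hydrogen and it lies between two carbonyls, so both prenyl groups can be added late, after every radical and oxidative step. Ten carbons and two alkenes are removed. The forward step must alkylate carbon, not oxygen, twice, under a base mild enough for the C-d hydroxyl/C-2 ketone pair.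

**10 ⇒ 9.** The C-1–C-2 bond is cut and C-2 is joined to the oxygen on C-d. This opens ring A and reduces the problem of S to a bridged lactone whose geometry allows only one arrangement. The forward step needs a dianion of the side chain, deprotonation at the terminal methyl and not at the isopropyl methine, and addition to a hindered lactone carbonyl with a tertiary alkoxide as leaving group.

**9 ⇒ 6 + 7 (through 8).** The C-4–C-5 bond is cut. The side chain is a C-acylated β-diketone, and 7 supplies C-5, C-6, C-1 and the isobutyryl group in one piece. What remains is a carboxylic acid on S. The forward step must acylate the central carbon of 7, not its oxygen, with a hindered bridgehead acid chloride.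

**6 ⇒ 5.** The O–CH3 bond of the ester is cut (functional group interconversion). The acid is needed for activation, and the ester is what the ring B closure delivers. The forward step must remove the methyl group without opening the lactone, or the two carboxyl groups on S would become equivalent.

**5 ⇒ 4.** The S–C-e and O–C-d bonds are cut. Both arise from adding the malonate carbon and one ester oxygen across the isopropenyl double bond. Ring B and the stereocentres C-d and S disappear, and S becomes a prochiral malonate carbon. The forward step needs 6-endo radical closure and capture of the tertiary cation by the ester on the same face.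

**4 ⇒ 3.** The O–Si bond is cut. The free alcohol is what the first C–C bond formation tolerates, and the ether is what every later step needs. The forward step is silylation of a hindered tertiary alcohol.

**3 ⇒ 1 + 2.** The S–C-a and C-b–C-c bonds are cut, the retron of a radical addition followed by 5-exo closure on a 1,6-diene. The whole carbon framework of rings B and C reduces to a terpene alcohol that already holds C-f in the right configuration, plus a three-carbon diester. The forward step must attack the vinyl group and not the trisubstituted alkene, and must close the ring with C-b/C-c trans and the arm cis to oxygen. This is the weakest demand of the plan.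

## Other disconnections considered

**Alternative 1:** The cut goes through the two exocyclic bonds of ring C, C-c–C-d and C-b–C-a, so ring C is bought as cyclopent-2-en-1-one A1.

- Forward key step: a copper-catalysed enantioselective 1,4-addition of isopropenylmagnesium bromide A2 to A1 makes C-c–C-d. The magnesium enolate is intercepted by dimethyl methylidenemalonate A3 to make C-b–C-a and give keto malonate A4. A methyl Grignard addition to the C-f ketone would then reach 3.
- In its favour: the electrophile enters anti to the new C-c substituent, so the trans relation that becomes the ring fusion rests on a dependable steric rule. There is no second alkene to compete, and C-f is set afterwards anti to the C-b arm.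
- Against it here: the absolute configuration depends on a chiral catalyst acting on the least cooperative cyclic enone with an alkenyl Grignard reagent. A3 polymerises readily and must be made fresh. The methyl addition runs on a substrate with an acidic malonate proton. The step does nothing for ring B, C-d or S, which would still need steps 3 to 6.
- Comparison: on structure it reaches the same intermediate 3 in three operations where the chosen plan needs one. On mechanism, a polar, sterically ruled addition replaces a radical closure whose diastereoselectivity rests on a modest transition-state preference. On control of C-b/C-c and on regiochemistry this alternative is the better of the two. On the source of absolute configuration (chiral pool against catalyst) and on step count the chosen plan is ahead. It is therefore kept as the fallback for step 1.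

**Alternative 2:** The cut removes S–C-a and C-b–C-c together.

- Forward key step: triene A5 would come from 1 by oxidation at C-8 and Knoevenagel condensation with 2. On heating, its diene (S=C-e–C-d=C-c) adds to the vinyl group in an intramolecular [4+2] cycloaddition and closes rings B and C to the hydrindene gem-diester A6. Protonation of the C-d=C-e bond of A6 could then lead to the lactone of 5.
- In its favour: two rings, two C–C bonds and two stereocentres form in one concerted step. No stoichiometric oxidant is used. The two alkenes of 1 play different roles and cannot compete, which is a point on which it is better than step 1. C-f comes from the same chiral pool, on which it is equal.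
- Against it here: the diene carries two esters on its terminus, one necessarily cis, which crowds the s-cis conformer, and the dienophile is an unactivated vinyl group. The pair is poorly matched and would need high temperature, inviting 1,5-hydrogen shift and loss of the tertiary allylic alcohol. The endo/exo preference that decides cis or trans fusion and the facial bias from quaternary C-f are both expected to be weak. The later lactonisation needs acid in the presence of the ring C alcohol.
- Comparison: on structure it converges on the same lactone-labelled intermediate. On mechanism, a stereospecific pericyclic step replaces a radical chain, but neither secures the trans fusion, so the two are equal there. On step economy the triene costs about three steps and the lactone about five, against three for 5 in the chosen plan.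

**Alternative 3:** The cut is C-d–C-e.

- Forward key step: substrate A7 carries on C-c the silyl enol ether of a methyl ketone and on C-b a 2-(methoxycarbonyl)allyl arm. An iron hydride, formed from a trivalent iron salt and a silane, gives a hydrogen atom to the enol ether CH2. The tertiary α-silyloxy radical at C-d adds 6-endo to the acrylate terminus and, after reduction, gives the mono-ester A8.
- In its favour: C-d is made with its oxygen already in place, a nucleophilic radical is paired with an electron-poor alkene, and the conditions are neutral and mild. On functional-group tolerance this is better than the hot acetic acid of step 3. The ring-closing mode, a 6-endo radical closure of ring B, is equal.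
- Against it here: the configuration of C-d rests on the facial preference of an unconstrained radical, where the lactone bridge of the chosen plan allows only one outcome. A8 has hydrogen on S, so the second carbonyl must be added by acylating a ring B ester enolate. The spiro centre would then depend on axial against equatorial attack, and the C-2/C-4 labelling is lost. A7 needs ring C with three stereocentres, a methyl ketone and an acrylate arm before the key step, which is clearly longer.
- Comparison: on structure it solves C-d but leaves S open, while the chosen plan sets both in one step. On mechanism the two ring B closures are close relatives, reductive against oxidative. On step economy the chosen plan is ahead.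

Key step: step 6

Remarks on the chemistry:
- (R)-(−)-Linalool of high enantiomeric purity is taken to be commercially available.
- Every stereodescriptor of 9, 10 and 13 (S, C-b, C-c, C-d, C-f) was cross-checked. They agree with one another and with (R)-1, so no structure needed correction.
- The one change to the precursor of the key step is a tert-butyldimethylsilyl ether on the ring C alcohol, carried from step 2 to step 8.

## Route

Step 1
Reactants: 1 (R)-linalool; 2 dimethyl malonate
Product: 3 dimethyl 2-{[(1S,2R,5R)-2-hydroxy-2-methyl-5-(prop-1-en-2-yl)cyclopentyl]methyl}propanedioate (hydroxyl cis to the malonylmethyl arm; isopropenyl trans to it)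
Conditions: Mn(OAc)3·2H2O (2.2 equiv), Cu(OAc)2·H2O (0.2 equiv), 2 (4 equiv), AcOH, 60 °C
Reagents that add atoms: none
Why: Mn(OAc)3-mediated oxidative radical addition–cyclization of a malonate with a 1,6-diene: the malonyl radical should prefer the unsubstituted vinyl terminus C-a on steric grounds, the secondary C-b radical closes 5-exo onto the trisubstituted alkene faster than the dilute divalent copper can oxidise it, and Cu(OAc)2 then turns the tertiary C-d radical into the isopropenyl group. C-f is carried over from 1; C-b and C-c are set in the chair-like transition state of the 5-exo closure, where the malonylmethyl arm is expected to turn away from the isopropylidene terminus (trans to C-d) and from the C-f methyl (cis to oxygen); this preference is only moderate, so 3 has to be separated from its diastereomers.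

Step 2
Reactants: 3 hydroxy malonate
Product: 4 dimethyl 2-{[(1S,2R,5R)-2-[(tert-butyldimethylsilyl)oxy]-2-methyl-5-(prop-1-en-2-yl)cyclopentyl]methyl}propanedioate
Conditions: TBSOTf, 2,6-lutidine, CH2Cl2, 0 °C to rt
Reagents that add atoms: tert-butyldimethylsilyl trifluoromethanesulfonate (TBSOTf), CC(C)(C)[Si](C)(C)OS(=O)(=O)C(F)(F)F
Why: Silylation of a tertiary alcohol with a silyl triflate and a hindered pyridine base; the ether stops δ-lactonisation of the hydroxyl onto the cis malonate ester, should survive hot acetic acid and strong base, and keeps the alcohol out of the acid chloride and enolate steps. No stereocentre is touched.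

Step 3
Reactants: 4 silyl ether malonate
Product: 5 bridged lactone methyl ester (6-oxabicyclo[3.2.1]octan-7-one with CO2Me on bridgehead S and CH3 on bridgehead C-d; trans-fused at C-b/C-c to ring C carrying CH3 and OTBS on C-f)
Conditions: Mn(OAc)3·2H2O (2.5 equiv), KOAc, AcOH, 70 °C
Reagents that add atoms: none
Why: Mn(OAc)3-based oxidative radical cyclization ending in lactonisation, a known reaction type of alkenyl malonates: the malonyl radical at S closes 6-endo on the isopropenyl CH2 (C-e), because 5-exo closure would give a trans-fused bicyclo[3.3.0]octane and a primary radical, and trivalent manganese oxidises the tertiary C-d radical to the cation, which is captured by the ester carbonyl that is axial on the new chair, its methyl leaving as methyl acetate. A two-atom bridge can only span the 1,3-diaxial positions of the trans-fused chair, so C-d (oxygen axial, cis to H on C-b) and S (lactone carbonyl axial) form as one diastereomer dictated by C-b and C-c.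

Step 4
Reactants: 5 bridged lactone methyl ester
Product: 6 bridged lactone carboxylic acid (CO2H on S in place of CO2Me)
Conditions: LiI, EtOAc, reflux; then 1 M HCl, 0 °C
Reagents that add atoms: none
Why: Nucleophilic dealkylation of a methyl ester by iodide (SN2 at CH3); the lactone alkyl carbon is tertiary and cannot be attacked this way, so the two carboxyl groups on S stay differentiated. The β-carboxy lactone should not decarboxylate, because the enolate would place a double bond at a bridgehead of the bicyclo[3.2.1] system.

Step 5
Reactants: 6 bridged lactone carboxylic acid; 7 5-methylhexane-2,4-dione
Product: 9 silyl-protected lactone triketone (C-4 on S bonded to the central carbon C-5 of the enolised acetyl/isobutyryl diketone unit), via acid chloride 8 (not isolated)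
Conditions: (COCl)2, DMF (cat.), CH2Cl2, 0 °C to rt, evaporate; then 7, MgCl2, pyridine, CH2Cl2, 0 °C to rt; 1 M HCl wash
Reagents that add atoms: none
Why: Acid chloride formation through the Vilsmeier reagent (a bridgehead acyl chloride cannot form a ketene), then MgCl2/amine-mediated C-acylation of the β-diketone at its central carbon, which gives the magnesium chelate of the triacylmethane and so suppresses O-acylation and double acylation. The new C-4–C-5 bond sits on the free carboxyl carbon, leaving the lactone carbonyl as the marked C-2; no stereocentre is formed.

Step 6
Reactants: 9 silyl-protected lactone triketone
Product: 10 silyl-protected bis-desprenyl derivative of the target (ring A closed with CH2 at C-1; free axial hydroxyl on C-d; OTBS on C-f)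
Conditions: LiN(iPr)2 (3.3 equiv), THF, −78 to 0 °C; AcOH, −78 °C
Reagents that add atoms: none
Why: LiN(iPr)2 first removes the enolic proton of the triacylmethane and then, under kinetic control at −78 °C, a proton of the acetyl CH3 (the isopropyl methine is tertiary, more hindered and less acidic), giving a dianion whose terminal carbon C-1 is its most basic and most nucleophilic site. On warming, C-1 adds to the lactone carbonyl C-2 from the exo face of the oxabicyclo[3.2.1]octanone and the tetrahedral intermediate collapses with loss of the tertiary C-d alkoxide; the closest known reaction type is the Claisen (Dieckmann-type) cyclization of a 3,5-dioxo ester to a cyclohexane-1,3,5-trione, here with a lactone as the ester. Ring A closes in the 6-exo-trig mode, the C-2 carbonyl oxygen staying outside the new ring. The third equivalent of base, or the released alkoxide, deprotonates C-1 of the product between C-2 and C-6, so the ring A dianion is the thermodynamic sink and the alkoxide cannot reverse the condensation. No stereocentre is created: S keeps its four bonds and its configuration is read out from the lactone, because the only ester-type carbonyl within reach of C-1 is the one tied to the ring B oxygen, so C-2 ends beside C-1 and the acyl-bearing C-5 beside C-4. The selectivities needed are site-selective deprotonation (CH3 over CH(CH3)2, secured by the hindered amide base at low temperature) and C- over O-acylation (secured by the lithium dianion, whose charge is concentrated on the terminal carbon). The silyl ether keeps the ring C alcohol from consuming base, and a cold, weakly acidic quench limits dehydrative closure of the C-d hydroxyl onto C-2.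

Step 7
Reactants: 10 silyl-protected bis-desprenyl derivative of the target; 11 prenyl bromide (1-bromo-3-methylbut-2-ene)
Product: 12 tert-butyldimethylsilyl ether of the target (two prenyl groups on C-1; OTBS on C-f)
Conditions: NaOMe (3.2 equiv), 11 (2.5 equiv), MeOH, 0 °C to rt
Reagents that add atoms: none
Why: Exhaustive C-alkylation of a cyclic β-triketone at its only CH2 (C-1, between C-2 and C-6) with an allylic bromide in methanolic methoxide, the usual way to gem-dialkylate acylphloroglucinol-type triones; the protic medium favours C- over O-alkylation and keeps the C-d hydroxyl largely protonated. C-1 receives two identical groups, so no stereocentre arises.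

Step 8
Reactants: 12 tert-butyldimethylsilyl ether of the target
Product: 13 target
Conditions: HF·pyridine, pyridine, THF, 0 °C to rt
Reagents that add atoms: none
Why: Fluoride-mediated cleavage of the silyl ether under buffered, mildly acidic conditions that should spare the prenyl double bonds, the enolised triketone and both tertiary alcohols, and that avoid the alkoxide able to open ring A by retro-Claisen. C-1 is quaternary by now, so C-2 cannot dehydrate with the C-d hydroxyl.

## Compound list

1 | (R)-linalool, (3R)-3,7-dimethylocta-1,6-dien-3-ol | CC(C)=CCC[C@@](C=C)(C)O | starting material
2 | dimethyl malonate | COC(=O)CC(=O)OC | starting material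
3 | dimethyl 2-{[(1S,2R,5R)-2-hydroxy-2-methyl-5-(prop-1-en-2-yl)cyclopentyl]methyl}propanedioate | COC(=O)C(C[C@H]1[C@@H](CC[C@@]1(C)O)C(C)=C)C(=O)OC | intermediate
4 | tert-butyldimethylsilyl ether of 3 | COC(=O)C(C[C@H]1[C@@H](CC[C@@]1(C)O[Si](C)(C)C(C)(C)C)C(C)=C)C(=O)OC | intermediate
5 | bridged lactone methyl ester: γ-lactone from the axial carboxyl on S to the oxygen on C-d, CO2Me equatorial on S, trans ring fusion, OTBS on C-f cis to C-a | COC(=O)[C@]12C[C@H]3[C@@H](CC[C@@]3(C)O[Si](C)(C)C(C)(C)C)[C@](C)(C1)OC2=O | intermediate
6 | bridged lactone carboxylic acid (free CO2H on S, otherwise as 5) | OC(=O)[C@]12C[C@H]3[C@@H](CC[C@@]3(C)O[Si](C)(C)C(C)(C)C)[C@](C)(C1)OC2=O | intermediate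
7 | 5-methylhexane-2,4-dione | CC(C)C(=O)CC(C)=O | starting material
8 | acid chloride of 6 | ClC(=O)[C@]12C[C@H]3[C@@H](CC[C@@]3(C)O[Si](C)(C)C(C)(C)C)[C@](C)(C1)OC2=O | intermediate (not isolated)
9 | silyl-protected lactone triketone, precursor of the key step (enolised 2-acyl-1,3-diketone on S, lactone and silyl ether as in 6) | CC(C)C(/O)=C(C(C)=O)/C(=O)[C@]12C[C@H]3[C@@H](CC[C@@]3(C)O[Si](C)(C)C(C)(C)C)[C@](C)(C1)OC2=O | intermediate
10 | silyl-protected bis-desprenyl derivative of the target, product of the key step | CC(C)C(=O)C1=C(O)CC(=O)[C@]2(C[C@H]3[C@@H](CC[C@@]3(C)O[Si](C)(C)C(C)(C)C)[C@@](C)(O)C2)C1=O | intermediate
11 | prenyl bromide, 1-bromo-3-methylbut-2-ene | CC(C)=CCBr | starting material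
12 | tert-butyldimethylsilyl ether of the target (silyl group on the ring C oxygen) | CC(C)=CCC1(CC=C(C)C)C(=O)[C@]2(C[C@H]3[C@@H](CC[C@@]3(C)O[Si](C)(C)C(C)(C)C)[C@@](C)(O)C2)C(=O)C(C(=O)C(C)C)=C1O | intermediate
13 | target | CC(C)=CCC1(CC=C(C)C)C(=O)[C@]2(C[C@H]3[C@@H](CC[C@@]3(C)O)[C@@](C)(O)C2)C(=O)C(C(=O)C(C)C)=C1O | target

## Step count and least certain steps

Total step count: 8. Longest linear sequence: 8 steps (1 → 3 → 4 → 5 → 6 → 9 → 10 → 12 → 13). Compounds 2, 7 and 11 enter as purchased materials.

**Step 1 (radical addition–cyclization).** This is the least secure step. Two things can go wrong:
- the malonyl radical may add to the electron-richer trisubstituted alkene instead of the vinyl group;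
- the 5-exo closure may show poor diastereocontrol, giving cis C-b/C-c or the wrong relation to C-f, because the preference rests only on transition-state sterics around a quaternary carbon.

Fallback, setting out from 2 and returning at 3: Knoevenagel condensation of 2 with paraformaldehyde (Cu(OAc)2 cat., KOAc, AcOH, then thermal cracking) would give dimethyl methylidenemalonate F1, the compound labelled A3. Conjugate addition of isopropenylmagnesium bromide A2 to cyclopent-2-en-1-one A1 under CuBr·SMe2 with a chiral ferrocenyl diphosphine, with trapping of the magnesium enolate by F1 at −78 °C, would give the trans keto malonate F2, the compound labelled A4. After deprotonation of the malonate with NaH, MeMgBr/CeCl3 in THF at −78 °C should add to the ketone anti to the neighbouring arm and give 3.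

**Step 6 (key step).** Three processes threaten it:
- reversal at the tetrahedral intermediate, because a tertiary alkoxide is a poor leaving group and the lactone carbonyl is hindered;
- deacylation of the triacylmethane by the liberated alkoxide before ring closure;
- after the quench, acid-promoted dehydrative closure of the C-d hydroxyl onto C-2.

Fallback, setting out from 6 and returning at 10, with the order of the two acylations reversed so that the marked carbonyl reacts first: 6 is converted into its lithium carboxylate and treated with an excess of the dilithio dianion of 7 (LiN(iPr)2, THF, −78 to 0 °C). The terminal carbanion can only attack the lactone carbonyl and would give the seco triketo acid F3, with C-1–C-2 already formed. Activation of its carboxyl group (EDC·HCl, DMAP, CH2Cl2) should then acylate the central carbon C-5 intramolecularly, through the enol ester and acyl transfer, closing ring A at C-4–C-5 to give 10. The equatorial carboxyl cannot reach the axial C-d hydroxyl, so relactonisation on the wrong carbonyl is excluded.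

**Step 3 (oxidative lactonisation).** The tertiary cation may lose a proton to give alkenes instead of being captured by the ester, and the hindered alkylmalonate may enolise slowly, allowing partial loss of the silyl ether in hot acetic acid.

Fallback, setting out from 4 and returning at 5, under redox-neutral atom-transfer conditions: bromination of the malonate (NaH, NBS, THF, 0 °C) would give bromomalonate F4. Visible-light atom-transfer cyclization (Ru(bpy)3Cl2 cat., LiBr, DMF) should close ring B 6-endo to the tertiary bromide F5, either C-d epimer serving. On warming, F5 ionises and lactonises through the axial ester with loss of bromomethane to give 5.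

**Step 7 (double prenylation).** Three processes threaten it:
- O-prenylation of the enolate;
- a stalled second alkylation at the crowded C-1;
- once C-1 is quaternary, opening of ring A by retro-Claisen attack of the C-d alkoxide, or of methoxide, on the non-enolisable C-2.

Fallback, setting out from 10 and returning at 12, under essentially neutral conditions: zerovalent palladium-catalysed Tsuji–Trost allylation (Pd(PPh3)4 cat., allyl methyl carbonate, THF, rt) should give the C-1 diallyl compound F6, any O-allyl isomer being returned to carbon through the π-allyl complex. Cross-metathesis with excess 2-methylbut-2-ene (second-generation Grubbs catalyst, (H2IMes)(PCy3)Cl2Ru=CHPh, CH2Cl2, 40 °C) would then convert both allyl groups into prenyl groups and give 12.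

## Further compounds

F1 | step 1 | dimethyl methylidenemalonate | COC(=O)C(=C)C(=O)OC
F2 | step 1 | dimethyl 2-{[(1S,2R)-5-oxo-2-(prop-1-en-2-yl)cyclopentyl]methyl}propanedioate (trans keto malonate) | COC(=O)C(C[C@H]1[C@@H](CCC1=O)C(C)=C)C(=O)OC
F3 | step 6 | seco triketo acid: ring B with CO2H (C-4) and the 6-methyl-1,3,5-trioxoheptyl chain (C-2, C-1, C-6, C-5, isobutyryl) on S, free hydroxyl on C-d, OTBS on C-f | CC(C)C(=O)CC(=O)CC(=O)[C@@]1(C(O)=O)C[C@H]2[C@@H](CC[C@@]2(C)O[Si](C)(C)C(C)(C)C)[C@@](C)(O)C1
F4 | step 3 | dimethyl 2-bromo-2-{[(1S,2R,5R)-2-[(tert-butyldimethylsilyl)oxy]-2-methyl-5-(prop-1-en-2-yl)cyclopentyl]methyl}propanedioate | COC(=O)C(Br)(C[C@H]1[C@@H](CC[C@@]1(C)O[Si](C)(C)C(C)(C)C)C(C)=C)C(=O)OC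
F5 | step 3 | trans-hydrindane gem-diester with tertiary bromide on C-d (either epimer) and OTBS on C-f | COC(=O)C1(C(=O)OC)C[C@H]2[C@@H](CC[C@@]2(C)O[Si](C)(C)C(C)(C)C)C(C)(Br)C1
F6 | step 7 | C-1 diallyl analogue of 12 | C=CCC1(CC=C)C(=O)[C@]2(C[C@H]3[C@@H](CC[C@@]3(C)O[Si](C)(C)C(C)(C)C)[C@@](C)(O)C2)C(=O)C(C(=O)C(C)C)=C1O
A1 | alternative 1 | cyclopent-2-en-1-one | O=C1C=CCC1
A2 | alternative 1 | isopropenylmagnesium bromide | CC(=C)[Mg]Br
A3 | alternative 1 | dimethyl methylidenemalonate | COC(=O)C(=C)C(=O)OC
A4 | alternative 1 | trans-2-(malonylmethyl)-3-isopropenylcyclopentanone, dimethyl 2-{[(1S,2R)-5-oxo-2-(prop-1-en-2-yl)cyclopentyl]methyl}propanedioate | COC(=O)C(C[C@H]1[C@@H](CCC1=O)C(C)=C)C(=O)OC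
A5 | alternative 2 | dimethyl 2-[(2E,6R)-6-hydroxy-2,6-dimethylocta-2,7-dien-1-ylidene]propanedioate (triene) | COC(=O)C(C(=O)OC)=C/C(C)=C/CC[C@@](C)(O)C=C
A6 | alternative 2 | trans-fused hydrindene gem-diester with C-d=C-e double bond and free ring C carbinol | COC(=O)C2(C[C@H]3[C@@H](CC[C@@]3(C)O)C(C)=C2)C(=O)OC
A7 | alternative 3 | methyl 2-methylidene-3-(cyclopentyl)propanoate substrate: ring C with OSiEt3 and CH3 on C-f, the acrylate arm on C-b and the 1-(tert-butyldimethylsilyloxy)vinyl group on C-c | COC(=O)C(=C)C[C@H]1[C@@H](CC[C@@]1(C)O[Si](CC)(CC)CC)C(=C)O[Si](C)(C)C(C)(C)C
A8 | alternative 3 | trans-hydrindane mono-ester with silylated ring B and ring C carbinols | COC(=O)[C@@H]2C[C@H]3[C@@H](CC[C@@]3(C)O[Si](CC)(CC)CC)[C@@](C)(O[Si](C)(C)C(C)(C)C)C2
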